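The numbers in the tables were computed from invented constants.

Slowness does not describe the end of Tuesday's run: its two substrates together read 35.5% at 8.00 min and 34.5% at 20.0 min.

| setting | Tuesday's | Wednesday's | Friday's | flask |
|---|---|---|---|---|
| left-handed substrate | 0.50 mM | 0.50 mM | 0.50 mM | 0.50 mM |
| right-handed substrate | 0.50 mM | 0.50 mM | 0.50 mM | 0.50 mM |
| partner | 0.75 mM | 0.75 mM | 1.5 mM | 0.750 mM |
| free catalyst | 0.70 µM | 1.1 µM | 0.50 µM | 0.50 µM |
| remark | run made earlier | run made earlier | run made earlier |  |
| time |  |  |  | 15 min |

| run | time / min | left-handed substrate / % | right-handed substrate / % |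
|---|---|---|---|
| Tuesday's | 1.33 | 17.2 | 41.3 |
| Tuesday's | 3.00 | 9.0 | 37.0 |
| Tuesday's | 8.00 | 2.8 | 32.7 |
| Tuesday's | 20.0 | 3.4 | 31.1 |
| Wednesday's | 5.00 | 4.7 | 30.4 |
| Wednesday's | 10.0 | 2.6 | 28.9 |
| Wednesday's | 15.0 | 2.3 | 28.8 |
| Wednesday's | 20.0 | 2.2 | 28.2 |
| Friday's | 1.33 | 6.9 | 35.3 |
| Friday's | 3.00 | 1.6 | 26.5 |
| Friday's | 8.00 | 0.7 | 16.1 |
| Friday's | 20.0 | 0.1 | 8.7 |

(standard deviation of a reading: 0.5 percentage points)

- free catalyst is single-handed; left-handed substrate and right-handed substrate are mirror images of each other, charged as a racemate, each of them at the stated concentration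
- the numbers in the tables scatter with a standard deviation of 0.5 percentage points
- an excess is the difference of the two amounts in percent of their sum
- an excess is below zero if the other one leads

* part of the left-handed substrate and right-handed substrate charged together that has reacted at 15 min
* excess of left-handed product over right-handed product in the product at 15 min
* excess of right-handed substrate over left-handed substrate among what is left of the two at 15 min

Take the main step first. Each substrate consumed takes one partner, and the flask's [partner] of 0.750 mM is less than its 1.00 mM of substrates, so on this step partner is the limiting reagent and its charge allows c of 75.0%. Friday's run, with this flask's catalyst charge but 1.5 mM of partner, reads right-handed substrate falling from 16.1% at 8.00 min to 8.7% at 20.0 min, so the catalyst still turns over in that run.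

Next comes the preference between substrates. In Tuesday's run, ln(charge/left) is larger for left-handed substrate by a selectivity factor reading 5.66, so the remainder leans to right-handed substrate. No run reads the products, so no product excess is reckoned here.

Last comes a loss. Tuesday's and Wednesday's runs stall below the partner mark, with 0.0950 mM and 0.0540 mM of partner unaccounted for at 20.0 min, less with more catalyst. Replace the [partner] curve by its mean: if the loss runs at its own pace beside the catalysis, partner's lifetime goes as 1/[free catalyst], so the loss times the catalyst charge should hold constant, and the two runs give a ratio of 1.12. Averaged and scaled to this flask, the partner toll, meaning partner charged that ends in no product, is 0.126 mM. Tuesday's stall by 8.00 min scales to 11.2 min, earlier than 15 min, so c reckons to 62.4%. The mean overlooks that the toll shortens partner's life, an error growing with the toll's share, here 16.8% of the charge.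

The forecast, holding that “the catalyst is dying”, gave c 63.8%, above the 62.4% reckoned here, eP 44.2% and eS 77.9%.

The flask gives c 62.4%, eP −0.00526% and eS 75.1%.

    partner + catalyst intermediate A → free catalyst + left-handed product (k = 50000 L mol⁻¹ s⁻¹)
    partner + catalyst intermediate B → free catalyst + right-handed product (k = 11000 L mol⁻¹ s⁻¹)
    left-handed product ⇌ right-handed product (k = 0.0400 s⁻¹)
    free catalyst + left-handed substrate ⇌ catalyst intermediate A (K = 2500 L mol⁻¹, k = 3.20 × 10⁶ L mol⁻¹ s⁻¹)
    free catalyst + right-handed substrate ⇌ catalyst intermediate B (K = 2000 L mol⁻¹, k = 6.80 × 10⁵ L mol⁻¹ s⁻¹)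
    2 partner → self-condensation product (k = 2.30 L mol⁻¹ s⁻¹)

Left-handed product has a forward half-life of 0.29 min toward right-handed product, short against 15 min, and the flask ends with 31.2% of the first and 31.2% of the second. The flask's self-condensation product of 0.0598 mM holds 0.120 mM of partner and 0.00643 mM of partner stands free, beside the reckoned toll of 0.126 mM. On the neighbour charged with 0.200 µM of free catalyst, the same scaling puts the stall at 28.0 min, later than 15 min, with a toll of 0.315 mM and c of 43.5% at that stall. At 15 min that neighbour stands at c 49.9%, with 4.08% of its partner charge free and 0.221 mM of partner in self-condensation product.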